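(All runs come from a simulation with constants of no real substance, noise included.)

The trap is to chase the top of single product along the clock, when the better question is how much substrate stands beside it.

| setting | Wednesday's | Tuesday's | Thursday's | flask |
|---|---|---|---|---|
| substrate | 0.40 M | 0.40 M | 0.60 M | 0.40 M |
| reagent | 0.24 M (fed, over 30 s) | 0.96 M (fed, over 30 s) | 0.48 M (fed, over 30 s) | 0.480 M (fed, over 30 s) |
| capture agent | 0.40 M | 0.40 M | 0.40 M | 0.400 M |
| remark | run made earlier | run made earlier | run made earlier |  |
| time |  |  |  | 25 min |

Reagent makes single product from substrate and bis adduct from single product. Since reagent multiplies both rates, single product stops rising where the two rates are equal, whatever reagent is then present. So at the top, the fraction of single product over the fraction of substrate equals one number, the ratio of the two rate constants, the selectivity factor.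

- Wednesday's (time / min: single product / %, triple product / %, substrate / %): 0.250: 6, 0, 65; 0.667: 24, 1, 36; 1.50: 30, 3, 16; 4.00: 29, 2, 6; 10.0: 30, 3, 4; 25.0: 28, 1, 2
- Tuesday's (time / min: single product / %, triple product / %, substrate / %): 0.250: 28, 1, 49; 0.667: 29, 13, 5; 1.50: 13, 42, 0; 4.00: 1, 54, 0; 10.0: 0, 54, 0; 25.0: 0, 55, 1
- Thursday's (time / min: single product / %, triple product / %, substrate / %): 0.250: 13, 0, 53; 0.833: 31, 3, 14; 2.50: 30, 6, 9; 8.00: 25, 8, 3; 25.0: 28, 6, 0

(standard deviation of a reading: 2 percentage points)

Thursday's highest reading, at 0.833 min, has 31% of single product over 14% of substrate; taking that reading as the top, with its scatter, I read a factor of 2.21. I integrate single product against substrate in closed form, with no substrate lost to self-condensation. The top then stands at the factor raised to the power minus one over the factor less one, and this is the ceiling, the top fraction of the charge in single product 52.0%. As my own rough estimate, I scale this ceiling down by the share of substrate that has self-condensed.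

Thursday's reading reaches 59.6% of the ceiling. The new flask has less substrate and more reagent for each substrate, so I expect a best between 31% and 52.0%.

- the moment within 25 min at which there is most single product
- the amount of single product, in percent of the substrate charged, at that time
- earliest time at which at least nineteen twentieths of that best amount are there, in min
- latest time at which they still are, in min

The forecast gives 33% at 0.85 min, with the window from 0.56 min to 1.15 min. It puts the top where “formation from the dwindling substrate equals loss to bis adduct”, the same condition as mine.

The flask gives 35.8% at 0.732 min, earlier than forecast, with the window from 0.549 min to 1.07 min. At that best time, self-condensation product holds 32.9% of the substrate charged. The ceiling scaled down by that share gives 34.9%.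

    substrate + reagent → single product (k = 0.160 M⁻¹ s⁻¹)
    reagent + single product → bis adduct (k = 0.0710 M⁻¹ s⁻¹)
    reagent + bis adduct → triple product (k = 0.120 M⁻¹ s⁻¹)
    bis adduct + capture agent → trapped intermediate (k = 0.0350 M⁻¹ s⁻¹)
    2 substrate → self-condensation product (k = 0.0310 M⁻¹ s⁻¹)

In the neighbour flask with 0.24 M of substrate, I have the share of self-condensation product from the end, not from the top: 22.5% at 25.0 min. The ceiling scaled down by that end share gives 40.3%. The computed best of that flask is 41.4%.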